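| flask | starting material | coupling partner | protic impurity | remark | time |
|---|---|---|---|---|---|
| ochre | 0.34 M | 1.2 equiv | 0.34 M | run made earlier |  |
| red | 0.34 M | 1.9 equiv | 0.34 M | run made earlier |  |
| amber | 0.34 M | 2.5 equiv | 0.51 M | run made earlier |  |
| flask | 0.34 M | 2.50 equiv | 0.340 M |  | 1.5 h |

- ochre (time / min: product / %): 6.00: 38.9; 20.0: 73.8; 30.0: 76.1; 50.0: 76.9; 60.0: 76.6; 90.0: 76.1
- red (time / min: product / %): 6.00: 50.3; 20.0: 84.4; 30.0: 86.9; 50.0: 84.4; 60.0: 87.4; 90.0: 87.2
- amber (time / min: product / %): 8.00: 66.6; 25.0: 84.0; 40.0: 85.6; 60.0: 85.5; 90.0: 82.5

(scatter of a reading: 1 percentage point)

- the reaction counts as stopped when no species that holds the starting material changes by six tenths of a point or more over the second half of the time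

1. which holds at 1.5 h: what has brought the reaction to rest, or that it has not come to rest (all of the starting material has reacted / it is still moving / forward and back rates have come level / the coupling partner has run out first)
2. product at 1.5 h, in percent of the starting material charged

**Nearest run.** Amber is the simulated run to read, because it has the flask's 2.5 equiv of coupling partner. The two differ in protic impurity: 0.51 M in amber, 0.340 M in the flask. Average amber's readings from 40.0 min on, and product stands at 84.5%.

**Two routes.** Read the missing points as starting material lost to the protic impurity, one for one. Partner and impurity then compete for it. On that reading, amber's partner gives up 0.287 M and its impurity 0.0526 M. Take half of each: 0.144 M of partner and 0.0263 M of impurity. Subtract these from the charges to get run means. Amber then reads 3.74 for the selectivity factor, the points of product per point lost, multiplied by mean impurity over mean partner. Ochre from 30.0 min on stands at 76.4% and reads 3.50. Red stands at 86.5% and reads 4.06.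

**My reckoning.** Subtract the same amounts from the flask's charges. The flask then has a ratio of product to loss of 8.43, higher than amber's 5.45, because it holds less impurity against the same partner. So I expect 89.4% of product. Amber's readings stop rising by 40.0 min, earlier than the flask's 1.5 h. I therefore expect the flask at rest with starting material as limiting reagent and 0.546 M of partner over.

**The forecast.** It gives 91% and the end state "forward and back rates have come level", holding that “the impurity pushes the balance backward”, and my reckoning differs from it on that end state.

    starting material + protic impurity → quenched substrate (k = 0.240 /M/min)
    starting material + coupling partner → intermediate + by-product (k = 0.950 /M/min)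
    intermediate → product (k = 0.220 /min)

**The result.** The flask gives 89.4% at 1.5 h, and its end state is: all of the starting material has reacted. Its starting material stands at 0% and its quenched substrate at 10.6%. Now use the factor on the neighbouring flask with 0.85 M of protic impurity, its other charges as in the flask. The same subtractions give a ratio of product to loss of 3.21, so 76.2% of product. That neighbour gives 77.6%.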